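The lactone is numbered O1, C2(=O), C3(=CH2), C4, C5. It is cut at O1–C5 and at C3–C2; the piece that drops out, O1–C2(=O), is one molecule of CO2. The vinylic C3 and the sp3 carbinol carbon C5 are 1,3-related, so a C3 alkenylboronate that carries a C5 mesylate can clamp CO2. Copper-catalysed carboxylation makes C3–C2, and the caesium acrylate formed closes the ring by SN2 at C5 with inversion. The precursor is the fully assembled coumarin epoxy ether. It comes from (S)-epichlorohydrin by two alkynylations, a methylalumination, an internal-selective hydroalumination/borylation, a Sharpless epoxidation and a Mitsunobu etherification.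

Key step: step 8

Assumption: hydrangetin (7-hydroxy-8-methoxycoumarin, 10) is taken as purchasable from natural-product suppliers; all other inputs are catalogue reagents.

Step 1
Reactants: 1 (S)-epichlorohydrin
Product: 2 (2S)-1-chloropent-4-yn-2-ol
Conditions: HC≡CH, n-BuLi, THF, −78 °C; BF3·OEt2, then 1, −78 °C
Reagents that add atoms: acetylene C#C
Why: BF3-promoted alkynylation of an epoxide (Yamaguchi–Hirao conditions): the alkynyl nucleophile should open the activated oxirane at its unsubstituted CH2 at −78 °C faster than it displaces the primary chloride, so the stereocentre is not touched and stays S.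

Step 2
Reactants: 2 (2S)-1-chloropent-4-yn-2-ol
Product: 4 (2E,5S)-6-chloro-3-methylhex-2-ene-1,5-diol, via E-alkenyldimethylalane 3 (not isolated)
Conditions: AlMe3 (3.5 equiv), Cp2ZrCl2 (0.5 equiv), CH2Cl2, 0 → 23 °C; then (CH2O)n, THF, 0 → 23 °C
Reagents that add atoms: trimethylaluminium C[Al](C)C; paraformaldehyde (as formaldehyde) C=O
Why: Zirconium-catalysed methylalumination of a terminal alkyne (Negishi carboalumination): syn addition of Me–Al with methyl on the internal carbon gives the E-alkenylalane 3 (the hydroxyl rides as its aluminium alkoxide), whose C–Al bond should add to formaldehyde with retention of the double-bond geometry.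

Step 3
Reactants: 4 (2E,5S)-6-chloro-3-methylhex-2-ene-1,5-diol
Product: 6 (2E,5R)-3-methyloct-2-en-7-yne-1,5-diol, via terminal epoxide 5 (not isolated)
Conditions: LiC≡CH·H2NCH2CH2NH2 (5 equiv), DMSO, 0 °C → rt
Reagents that add atoms: lithium acetylide ethylenediamine complex [Li]C#C.NCCN
Why: Excess acetylide first deprotonates both hydroxyls, the chlorohydrin alkoxide closes to epoxide 5 (intramolecular Williamson reaction, carbinol C–O bond kept), and acetylide then opens 5 at its CH2 terminus by SN2, so the descriptor changes to R only through the priority switch.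

Step 4
Reactants: 6 (2E,5R)-3-methyloct-2-en-7-yne-1,5-diol
Product: 8 (2E,5R)-3-methyl-7-(4,4,5,5-tetramethyl-1,3,2-dioxaborolan-2-yl)octa-2,7-diene-1,5-diol, via internal alkenylalane 7 (not isolated)
Conditions: i-Bu2AlH (3.4 equiv), NiCl2(dppp) (5 mol %), THF, 0 → 22 °C; then MeOBpin, 0 → 22 °C
Reagents that add atoms: 2-methoxy-4,4,5,5-tetramethyl-1,3,2-dioxaborolane COB1OC(C)(C)C(C)(C)O1
Why: Nickel-hydride-catalysed internal-selective (Markovnikov) hydroalumination of an alkyl-substituted terminal alkyne, where the dppp ligand places aluminium on the substituted carbon, followed by Al-to-B exchange with the methyl borate; the hydroxyls are first converted to aluminium alkoxides by the extra hydride and the trisubstituted alkene should be inert.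

Step 5
Reactants: 8 (2E,5R)-3-methyl-7-(4,4,5,5-tetramethyl-1,3,2-dioxaborolan-2-yl)octa-2,7-diene-1,5-diol
Product: 9 (2R)-1-[(2R,3R)-3-(hydroxymethyl)-2-methyloxiran-2-yl]-4-(4,4,5,5-tetramethyl-1,3,2-dioxaborolan-2-yl)pent-4-en-2-ol
Conditions: Ti(OiPr)4 (20 mol %), D-(−)-diethyl tartrate (24 mol %), t-BuOOH (anhydrous, decane), 4 Å MS, CH2Cl2, −20 °C
Reagents that add atoms: tert-butyl hydroperoxide CC(C)(C)OO
Why: Sharpless asymmetric epoxidation: with the D-(−)-tartrate the titanium peroxo complex should deliver oxygen to the face of the E-allylic alcohol that gives the 2R,3R epoxy alcohol (mirror image of the geraniol/L-(+)-tartrate case), under reagent control; the electron-poor alkenylboronate is not an allylic alcohol and should not be epoxidised.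

Step 6
Reactants: 9 (2R)-1-[(2R,3R)-3-(hydroxymethyl)-2-methyloxiran-2-yl]-4-(4,4,5,5-tetramethyl-1,3,2-dioxaborolan-2-yl)pent-4-en-2-ol; 10 hydrangetin (7-hydroxy-8-methoxy-2H-chromen-2-one)
Product: 11 7-({(2R,3R)-3-[(2R)-2-hydroxy-4-(4,4,5,5-tetramethyl-1,3,2-dioxaborolan-2-yl)pent-4-en-1-yl]-3-methyloxiran-2-yl}methoxy)-8-methoxy-2H-chromen-2-one
Conditions: PPh3, DIAD (1.05 equiv each), THF, 0 °C → rt
Reagents that add atoms: none
Why: Mitsunobu etherification: the primary epoxy carbinol should be activated much faster than the flanked secondary alcohol, and the acidic 7-hydroxycoumarin (pKa about 8) displaces the oxyphosphonium group at CH2, so no stereocentre is involved.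

Step 7
Reactants: 11 7-({(2R,3R)-3-[(2R)-2-hydroxy-4-(4,4,5,5-tetramethyl-1,3,2-dioxaborolan-2-yl)pent-4-en-1-yl]-3-methyloxiran-2-yl}methoxy)-8-methoxy-2H-chromen-2-one
Product: 12 (2R)-1-[(2R,3R)-3-{[(8-methoxy-2-oxo-2H-chromen-7-yl)oxy]methyl}-2-methyloxiran-2-yl]-4-(4,4,5,5-tetramethyl-1,3,2-dioxaborolan-2-yl)pent-4-en-2-yl methanesulfonate
Conditions: MsCl, Et3N, CH2Cl2, −10 → 0 °C
Reagents that add atoms: methanesulfonyl chloride CS(=O)(=O)Cl
Why: Sulfonylation on oxygen forms an O–S bond and leaves the C–O bond intact, so the carbinol keeps its R configuration; epoxide, boronate and coumarin should be inert to MsCl/Et3N at 0 °C.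

Step 8
Reactants: 12 (2R)-1-[(2R,3R)-3-{[(8-methoxy-2-oxo-2H-chromen-7-yl)oxy]methyl}-2-methyloxiran-2-yl]-4-(4,4,5,5-tetramethyl-1,3,2-dioxaborolan-2-yl)pent-4-en-2-yl methanesulfonate
Product: 14 7-{[(2R,3R)-3-methyl-3-{[(2S)-4-methylidene-5-oxooxolan-2-yl]methyl}oxiran-2-yl]methoxy}-8-methoxy-2H-chromen-2-one, via caesium acrylate 13 (not isolated)
Conditions: (IPr)CuCl (10 mol %; IPr = 1,3-bis(2,6-diisopropylphenyl)imidazol-2-ylidene), CsF (3 equiv), CO2 (1 atm), dry DMF, 60 °C
Reagents that add atoms: carbon dioxide O=C=O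
Why: Fluoride converts (IPr)CuCl into (IPr)CuF, boron-to-copper transmetalation gives the 1,1-disubstituted alkenylcopper at lactone C3, and CO2 inserts into the C–Cu bond (C3–C2 bond) to give a copper acrylate that CsF releases as caesium acrylate 13. The carboxylate oxygen then displaces the mesylate at C5 intramolecularly (O1–C5 bond), a 5-exo-tet closure of the lactone ring. The closest known reaction types are the copper-catalysed carboxylation of alkenylboronic esters with CO2 and the caesium carboxylate displacement of secondary sulfonates, run here in tandem (in situ O-alkylation of such carboxylates by alkyl halides is routine). The C5 stereocentre is set by the substrate: backside attack inverts the R mesylate to the S lactone carbon, and the epoxide centres are not involved. O-alkylation at C5 must beat elimination of the mesylate and attack on the epoxide: the five-membered transition state gives a high effective molarity, the epoxide carbons could only be reached through seven- or eight-membered rings, and CsF in DMF is a poor base and nucleophile towards a secondary sulfonate. The alkenylcopper must also take up CO2 before it is protonated, which strictly dry conditions under a CO2 atmosphere should secure.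

Compound list
1 | (S)-epichlorohydrin, (2S)-2-(chloromethyl)oxirane | ClC[C@@H]1CO1 | starting material
2 | (2S)-1-chloropent-4-yn-2-ol | ClC[C@H](CC#C)O | intermediate
3 | [(1E,4S)-5-chloro-4-(dimethylalumanyloxy)-2-methylpent-1-en-1-yl]dimethylalumane (E-alkenylalane, not isolated) | C[Al](C)/C=C(\C)C[C@@H](CCl)O[Al](C)C | intermediate
4 | (2E,5S)-6-chloro-3-methylhex-2-ene-1,5-diol | OC/C=C(\C)C[C@@H](CCl)O | intermediate
5 | lithium (2E)-3-methyl-4-[(2S)-oxiran-2-yl]but-2-en-1-olate (terminal epoxide, not isolated) | [Li]OC/C=C(\C)C[C@H]1CO1 | intermediate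
6 | (2E,5R)-3-methyloct-2-en-7-yne-1,5-diol | OC/C=C(\C)C[C@@H](CC#C)O | intermediate
7 | internal alkenyl(diisobutyl)alane of 6, both hydroxyls as diisobutylaluminium alkoxides (not isolated) | C=C([Al](CC(C)C)CC(C)C)C[C@H](C/C(C)=C/CO[Al](CC(C)C)CC(C)C)O[Al](CC(C)C)CC(C)C | intermediate
8 | (2E,5R)-3-methyl-7-(4,4,5,5-tetramethyl-1,3,2-dioxaborolan-2-yl)octa-2,7-diene-1,5-diol | C=C(B1OC(C)(C)C(C)(C)O1)C[C@H](C/C(C)=C/CO)O | intermediate
9 | (2R)-1-[(2R,3R)-3-(hydroxymethyl)-2-methyloxiran-2-yl]-4-(4,4,5,5-tetramethyl-1,3,2-dioxaborolan-2-yl)pent-4-en-2-ol | C=C(B1OC(C)(C)C(C)(C)O1)C[C@H](C[C@@]2(C)O[C@@H]2CO)O | intermediate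
10 | hydrangetin, 7-hydroxy-8-methoxy-2H-chromen-2-one | COc1c(O)ccc2ccc(=O)oc12 | starting material
11 | 7-({(2R,3R)-3-[(2R)-2-hydroxy-4-(4,4,5,5-tetramethyl-1,3,2-dioxaborolan-2-yl)pent-4-en-1-yl]-3-methyloxiran-2-yl}methoxy)-8-methoxy-2H-chromen-2-one | C=C(B1OC(C)(C)C(C)(C)O1)C[C@H](C[C@@]2(C)O[C@@H]2COc2ccc3ccc(=O)oc3c2OC)O | intermediate
12 | (2R)-1-[(2R,3R)-3-{[(8-methoxy-2-oxo-2H-chromen-7-yl)oxy]methyl}-2-methyloxiran-2-yl]-4-(4,4,5,5-tetramethyl-1,3,2-dioxaborolan-2-yl)pent-4-en-2-yl methanesulfonate | C=C(B1OC(C)(C)C(C)(C)O1)C[C@H](C[C@@]2(C)O[C@@H]2COc2ccc3ccc(=O)oc3c2OC)OS(C)(=O)=O | intermediate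
13 | caesium (4R)-4-(methanesulfonyloxy)-5-[(2R,3R)-3-{[(8-methoxy-2-oxo-2H-chromen-7-yl)oxy]methyl}-2-methyloxiran-2-yl]-2-methylidenepentanoate (not isolated) | C=C(C(=O)[O-])C[C@H](C[C@@]2(C)O[C@@H]2COc2ccc3ccc(=O)oc3c2OC)OS(C)(=O)=O.[Cs+] | intermediate
14 | 7-{[(2R,3R)-3-methyl-3-{[(2S)-4-methylidene-5-oxooxolan-2-yl]methyl}oxiran-2-yl]methoxy}-8-methoxy-2H-chromen-2-one | C=C1C[C@@H](C[C@@]2(C)O[C@@H]2COc2ccc3ccc(=O)oc3c2OC)OC1=O | target

Total step count: 8. Longest linear sequence: 8 steps (1 to 14); hydrangetin 10 enters at step 6.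

Steps most likely to fail

Step 8. The secondary mesylate may be lost by fluoride-induced elimination, or the alkenylcopper may be protonated before it takes up CO2, so that the alkylative ring closure never occurs. The fallback sets out from 11 and comes back at 14; it closes the ring by acylation with retention after the carbinol has been inverted. A Mitsunobu esterification of 11 with 4-nitrobenzoic acid (PPh3, DIAD, THF) should give the inverted S 4-nitrobenzoate F1. Methanolysis (K2CO3, MeOH, 0 °C) should free the S alcohol F2. The same copper-catalysed carboxylation with CO2, now without a leaving group in the molecule, followed by acidification to about pH 5, should give the γ-hydroxy acid F3. F3 is lactonised (EDC·HCl, DMAP, CH2Cl2) to 14.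

Step 4. The nickel hydride has to work beside two aluminium alkoxides; this may erode the internal selectivity, stall the catalyst or cleave the allylic C–O bond reductively. The fallback sets out from 6 and comes back at 8; it masks both hydroxyls so that the catalyst sees a plain alkyl-substituted alkyne. Silylation (Et3SiCl, imidazole, DMF) should give the bis(triethylsilyl) ether F4. The same hydroalumination/borylation (i-Bu2AlH 1.3 equiv, NiCl2(dppp), then MeOBpin) should give the alkenylboronate F5. PPTS in MeOH removes both silyl groups to give 8.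

Step 5. The hydroperoxide may oxidise the C–B bond, or the chelating 1,5-diol may slow turnover of the titanium catalyst. The fallback sets out from 6 and comes back at 11; boron is introduced only after the oxidation. Alkenylalane 7 is quenched with I2 at −78 °C instead of the borate, which should give the alkenyl iodide F6. Sharpless epoxidation under the step 5 conditions should give the epoxy diol F7. Mitsunobu etherification with 10 should give the aryl ether F8. Miyaura borylation (B2pin2, PdCl2(PPh3)2, PPh3, KOPh, toluene, 50 °C) then gives 11.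

Further compounds
F1 | step 8 | (2S)-1-[(2R,3R)-3-{[(8-methoxy-2-oxo-2H-chromen-7-yl)oxy]methyl}-2-methyloxiran-2-yl]-4-(4,4,5,5-tetramethyl-1,3,2-dioxaborolan-2-yl)pent-4-en-2-yl 4-nitrobenzoate | C=C(B1OC(C)(C)C(C)(C)O1)C[C@@H](C[C@@]2(C)O[C@@H]2COc2ccc3ccc(=O)oc3c2OC)OC(=O)c1ccc(cc1)[N+](=O)[O-]
F2 | step 8 | 7-({(2R,3R)-3-[(2S)-2-hydroxy-4-(4,4,5,5-tetramethyl-1,3,2-dioxaborolan-2-yl)pent-4-en-1-yl]-3-methyloxiran-2-yl}methoxy)-8-methoxy-2H-chromen-2-one | C=C(B1OC(C)(C)C(C)(C)O1)C[C@@H](C[C@@]2(C)O[C@@H]2COc2ccc3ccc(=O)oc3c2OC)O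
F3 | step 8 | (4S)-4-hydroxy-5-[(2R,3R)-3-{[(8-methoxy-2-oxo-2H-chromen-7-yl)oxy]methyl}-2-methyloxiran-2-yl]-2-methylidenepentanoic acid | C=C(C(=O)O)C[C@@H](C[C@@]2(C)O[C@@H]2COc2ccc3ccc(=O)oc3c2OC)O
F4 | step 4 | (2E,5R)-3-methyl-1,5-bis(triethylsilyloxy)oct-2-en-7-yne | C#CC[C@H](C/C(C)=C/CO[Si](CC)(CC)CC)O[Si](CC)(CC)CC
F5 | step 4 | 2-[(4R,6E)-6-methyl-4,8-bis(triethylsilyloxy)octa-1,6-dien-2-yl]-4,4,5,5-tetramethyl-1,3,2-dioxaborolane | C=C(B1OC(C)(C)C(C)(C)O1)C[C@H](C/C(C)=C/CO[Si](CC)(CC)CC)O[Si](CC)(CC)CC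
F6 | step 5 | (2E,5S)-7-iodo-3-methylocta-2,7-diene-1,5-diol | C=C(I)C[C@H](C/C(C)=C/CO)O
F7 | step 5 | (2S)-1-[(2R,3R)-3-(hydroxymethyl)-2-methyloxiran-2-yl]-4-iodopent-4-en-2-ol | C=C(I)C[C@H](C[C@@]2(C)O[C@@H]2CO)O
F8 | step 5 | 7-({(2R,3R)-3-[(2S)-2-hydroxy-4-iodopent-4-en-1-yl]-3-methyloxiran-2-yl}methoxy)-8-methoxy-2H-chromen-2-one | C=C(I)C[C@H](C[C@@]2(C)O[C@@H]2COc2ccc3ccc(=O)oc3c2OC)O
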